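The hexasubstituted benzene ring (C4a, C5, C6, C7, C8, C8a), whose three oxygens (ring O1, free 5-OH, 7-OMe) all differ, is split into a four-carbon vinylketene and a two-carbon ynol ether. The ketene source is diazo ketone 17, a finished (2S,3S)-dihydropyranone ring with a 2-diazo-5-methylhex-4-enoyl group at C6. The partner is siloxyalkyne 30, which carries the (R)-configured hexanoate chain. In one operation (Wolff shift, [2+2], 4π opening, 6π closure) the step forms C5–C6, C7–C8 and C4a–C5. It fuses the arene onto the pyranone, seats all six substituents and delivers O1, O5 and O7 as ether, phenol and silyl ether. Two mild steps then finish the target.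

Key step: step 13

Remark: the β-dicarbonyl compounds 9, 16 and F2 are drawn as keto tautomers although they are largely enolised. The quaternary ring carbon of 32 is a transient stereocentre that is erased within the same step and is left undefined.

**Fragment A (steps 1–7)**

Step 1
Reactants: 1 ethyl (3S)-3-hydroxybutanoate
Product: 3 ethyl (2S,3S)-3-hydroxy-2-methylbutanoate, via dilithium alkoxide-enolate 2 (not isolated)
Conditions: LiN(iPr)2 (2.2 equiv), THF, −78 to −20 °C; MeI, DMPU, −78 to 0 °C
Reagents that add atoms: iodomethane, CI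
Why: Fráter–Seebach alkylation: the lithium-chelated dianion 2 should take up the methyl group on the face away from the C3 methyl substituent, which sets C2 as S (anti to the hydroxyl) while C3 comes unchanged from 1.

Step 2
Reactants: 3 ethyl (2S,3S)-3-hydroxy-2-methylbutanoate
Product: 4 ethyl (2S,3S)-2-methyl-3-(triethylsilyloxy)butanoate
Conditions: Et3SiCl, imidazole, CH2Cl2, 0 °C to rt
Reagents that add atoms: chlorotriethylsilane, CC[Si](Cl)(CC)CC
Why: Routine silyl ether formation; the triethylsilyl group should prevent retro-aldol cleavage and β-elimination in the basic steps 3 and 4 and is labile enough to leave in the acid step 5.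

Step 3
Reactants: 4 ethyl (2S,3S)-2-methyl-3-(triethylsilyloxy)butanoate
Product: 6 (3S,4S)-3-methyl-4-(triethylsilyloxy)pentan-2-one, via Weinreb amide 5 (not isolated)
Conditions: MeNH(OMe)·HCl (1.5 equiv), iPrMgCl (3.0 equiv), THF, −20 to 0 °C; then MeMgBr, 0 °C
Reagents that add atoms: methylmagnesium bromide, C[Mg]Br
Why: Weinreb ketone synthesis telescoped in one flask: the chloromagnesium amide turns the ester into amide 5, and its chelated adduct with MeMgBr cannot collapse before work-up, so addition should stop at the ketone and the α-centre is not enolised.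

Step 4
Reactants: 6 (3S,4S)-3-methyl-4-(triethylsilyloxy)pentan-2-one; 7 di-tert-butyl oxalate
Product: 9 tert-butyl (5S,6S)-5-methyl-2,4-dioxo-6-(triethylsilyloxy)heptanoate, via lithium enolate 8 (not isolated)
Conditions: LiN(iPr)2, THF, −78 °C; 7, −78 to 0 °C; AcOH
Reagents that add atoms: none
Why: Crossed Claisen condensation: kinetic deprotonation takes place at the unhindered methyl group, the non-enolisable oxalate 7 acylates enolate 8, and the product is stored as its stabilised enolate, which protects the C5 stereocentre until the acidic quench.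

Step 5
Reactants: 9 tert-butyl (5S,6S)-5-methyl-2,4-dioxo-6-(triethylsilyloxy)heptanoate
Product: 10 (2S,3S)-2,3-dimethyl-4-oxo-3,4-dihydro-2H-pyran-6-carboxylic acid
Conditions: CF3CO2H–CH2Cl2 (1:2), rt
Reagents that add atoms: none
Why: Acidolysis strips the silyl ether and the tert-butyl ester, and the liberated hydroxyl adds to the C2 ketone and loses water (cyclodehydration of a δ-hydroxy-β-diketone to a 2,3-dihydro-4-pyranone), both stereocentres being retained with the methyl groups trans-diequatorial.

Step 6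
Reactants: 10 (2S,3S)-2,3-dimethyl-4-oxo-3,4-dihydro-2H-pyran-6-carboxylic acid; 11 5-bromo-2-methylpent-2-ene
Product: 14 (2S,3S)-2,3-dimethyl-6-(5-methylhex-4-enoyl)-2,3-dihydro-4H-pyran-4-one, via acid chloride 12 (not isolated), via homoprenylzinc bromide 13 (not isolated)
Conditions: 10, (COCl)2, N,N-dimethylformamide (cat.), CH2Cl2, 0 °C to rt, evaporate; 11, Zn, LiCl, THF, 50 °C; combine, Pd(PPh3)4 (5 mol %), THF, 0 °C to rt
Reagents that add atoms: none
Why: Negishi acylation: zerovalent palladium inserts into the C–Cl bond of 12 and the weakly nucleophilic alkylzinc 13 transfers its chain only to the acylpalladium species, so the C4 carbonyl and the C5=C6 double bond, both open to attack by a Grignard reagent, should stay untouched.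

Step 7
Reactants: 14 (2S,3S)-2,3-dimethyl-6-(5-methylhex-4-enoyl)-2,3-dihydro-4H-pyran-4-one
Product: 17 (2S,3S)-6-(2-diazo-5-methylhex-4-enoyl)-2,3-dimethyl-2,3-dihydro-4H-pyran-4-one, via lithium enolate 15 (not isolated), via trifluoroacetyl ketone 16 (not isolated)
Conditions: LiN(SiMe3)2, THF, −78 °C; CF3CO2CH2CF3; aq. HCl wash; then MeSO2N3, Et3N, H2O (1 equiv), MeCN, rt
Reagents that add atoms: methanesulfonyl azide, CS(=O)(=O)N=[N+]=[N-]
Why: Detrifluoroacetylative diazo transfer (Danheiser variant of the Regitz reaction): the kinetic enolate 15 forms at the side-chain CH2, trifluoroacetylation activates this carbon for attack on the azide, and loss of the trifluoroacetyl group delivers the α-alkyl diazo ketone under conditions made for base-sensitive enones.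

**Fragment B (steps 8–12)**

Step 8
Reactants: 18 (4S)-4-benzyl-1,3-oxazolidin-2-one; 19 pentanoyl chloride
Product: 20 (4S)-4-benzyl-3-pentanoyl-1,3-oxazolidin-2-one
Conditions: Et3N, 4-(dimethylamino)pyridine (cat.), CH2Cl2, 0 °C to rt
Reagents that add atoms: none
Why: Nucleophile-catalysed N-acylation of the Evans auxiliary with an acid chloride, a standard reaction that leaves the C4 centre of the auxiliary untouched.

Step 9
Reactants: 20 (4S)-4-benzyl-3-pentanoyl-1,3-oxazolidin-2-one; 21 tert-butyl bromoacetate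
Product: 23 tert-butyl (3R)-3-{[(4S)-4-benzyl-2-oxo-1,3-oxazolidin-3-yl]carbonyl}hexanoate, via sodium Z-enolate 22 (not isolated)
Conditions: NaN(SiMe3)2, THF, −78 °C; 21, −78 to −30 °C
Reagents that add atoms: none
Why: Evans asymmetric alkylation: the chelated Z-enolate 22 should be attacked by the activated bromide on the face opposite to the benzyl group, which sets C3 of the hexanoate as R.

Step 10
Reactants: 23 tert-butyl (3R)-3-{[(4S)-4-benzyl-2-oxo-1,3-oxazolidin-3-yl]carbonyl}hexanoate
Product: 24 4-tert-butyl 1-methyl (2R)-2-propylbutanedioate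
Conditions: MeOMgBr (from MeMgBr and MeOH), MeOH–CH2Cl2, 0 °C
Reagents that add atoms: methanol (delivered as MeOMgBr), CO
Why: Evans-type transesterification: the weakly basic magnesium methoxide attacks the exocyclic imide carbonyl, releases the auxiliary without epimerisation and does not touch the hindered tert-butyl ester.

Step 11
Reactants: 24 4-tert-butyl 1-methyl (2R)-2-propylbutanedioate
Product: 26 tert-butyl (3R)-3-(dibromoacetyl)hexanoate, via lithium hemiketal alkoxide 25 (not isolated)
Conditions: CH2Br2 (2.2 equiv), lithium 2,2,6,6-tetramethylpiperidide (2.0 equiv), THF, −90 °C; 24, −90 to −78 °C; AcOH, −78 °C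
Reagents that add atoms: dibromomethane, BrCBr
Why: First half of the Kowalski homologation: dibromomethyllithium adds to the methyl ester much faster than to the tert-butyl ester, adduct 25 persists at low temperature, and the cold acid quench releases the dibromomethyl ketone with the α-centre intact.

Step 12
Reactants: 26 tert-butyl (3R)-3-(dibromoacetyl)hexanoate
Product: 30 tert-butyl (3R)-3-[(triisopropylsilyloxy)ethynyl]hexanoate, via dilithium bis-enolate 27 (not isolated), via bromo carbenoid 28 (not isolated), via dilithium ynolate 29 (not isolated)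
Conditions: LiN(SiMe3)2 (2.2 equiv), THF, −78 °C; t-BuLi (4.2 equiv, two of them re-lithiate the freed amine), −78 to 0 °C; iPr3SiCl (1.1 equiv), −78 to 0 °C; pH 7 buffer
Reagents that add atoms: chlorotriisopropylsilane, CC(C)[Si](Cl)(C(C)C)C(C)C
Why: Kowalski rearrangement: after both carbonyl groups are masked as enolates (27), bromine–lithium exchange gives carbenoid 28, whose secondary alkyl group migrates with retention to give ynolate 29, and the bulky chlorosilane should silylate the unhindered ynolate oxygen but not the tert-butyl ester enolate, which is reprotonated on work-up.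

**Union and end game (steps 13–15)**

Step 13
Reactants: 17 (2S,3S)-6-(2-diazo-5-methylhex-4-enoyl)-2,3-dimethyl-2,3-dihydro-4H-pyran-4-one; 30 tert-butyl (3R)-3-[(triisopropylsilyloxy)ethynyl]hexanoate
Product: 34 tert-butyl (3R)-3-[(2S,3S)-5-hydroxy-2,3-dimethyl-8-(3-methylbut-2-en-1-yl)-4-oxo-7-(triisopropylsilyloxy)-3,4-dihydro-2H-chromen-6-yl]hexanoate, via vinylketene 31 (not isolated), via vinylcyclobutenone 32 (not isolated), via dienylketene 33 (not isolated)
Conditions: 17 (1 equiv), 30 (1.5 equiv), degassed toluene (0.05 M), hν (405 nm LED), 20 °C until N2 evolution ends; then 110 °C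
Reagents that add atoms: none
Why: Excitation of 17 releases N2 with a 1,2-shift of the sp2 carbon C6 of the pyranone onto the former diazo carbon (Wolff rearrangement; in chromanone numbering the old C8a–C5 bond is traded for C8–C8a), and the vinylketene 31 so formed is captured at its central carbon by the electron-rich, side-chain-bearing carbon of 30 in a [2+2] cycloaddition that makes C5–C6 and C7–C8 and gives cyclobutenone 32. On heating, 32 opens reversibly (conrotatory 4π, cleaving C5–C8) to dienylketene 33, and the benzene ring is closed by a disrotatory 6π electrocyclisation in which the ketene carbon bonds to pyranone C5, the nucleophilic β-carbon of the enol ether and future C4a (C4a–C5), before tautomerisation to the hydrogen-bonded phenol pulls the cascade to 34. The closest known reaction type is the Danheiser benzannulation in its diazo ketone form with siloxyalkynes, α-alkyl vinylketenes being established partners in the cyclobutenone form and the Wolff shift of acyclic α-alkyl diazo ketones being known from Arndt–Eistert homologations with higher diazoalkanes. No lasting stereocentre is created (the quaternary carbon of 32 disappears on ring opening), and the three existing centres pass through neutral pericyclic events that neither break their bonds nor enolise C3. The regiochemistry needed, side chain beside the new phenol and silyloxy group beside the prenyl-bearing carbon, is secured by the polarisation of the oxygen-substituted alkyne, which also fixes the origin of the three oxygens: 5-OH from the ketene carbonyl, O7 from the ynol ether and O1 from the heterocycle. The chemoselectivity needed is Wolff shift over 1,2-hydride shift from the allylic CH2, which direct long-wavelength excitation without sensitiser, the good migratory aptitude of the sp2 carbon and an excess of 30 should favour, while 405 nm light leaves the enone and the product chromophores unexcited.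

Step 14
Reactants: 34 tert-butyl (3R)-3-[(2S,3S)-5-hydroxy-2,3-dimethyl-8-(3-methylbut-2-en-1-yl)-4-oxo-7-(triisopropylsilyloxy)-3,4-dihydro-2H-chromen-6-yl]hexanoate
Product: 36 tert-butyl (3R)-3-[(2S,3S)-5-hydroxy-7-methoxy-2,3-dimethyl-8-(3-methylbut-2-en-1-yl)-4-oxo-3,4-dihydro-2H-chromen-6-yl]hexanoate, via tetrabutylammonium phenoxide 35 (not isolated)
Conditions: Bu4NF (1.05 equiv), MeI (5 equiv), THF, 0 °C
Reagents that add atoms: iodomethane, CI
Why: Fluoride cleaves the aryl silyl ether and phenoxide 35 is methylated in situ (Williamson ether synthesis); the charge is generated at O7 only, and the 5-OH, hydrogen-bonded to the C4 carbonyl and less acidic, should stay free.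

Step 15
Reactants: 36 tert-butyl (3R)-3-[(2S,3S)-5-hydroxy-7-methoxy-2,3-dimethyl-8-(3-methylbut-2-en-1-yl)-4-oxo-3,4-dihydro-2H-chromen-6-yl]hexanoate
Product: 37 (3R)-3-[(2S,3S)-5-hydroxy-7-methoxy-2,3-dimethyl-8-(3-methylbut-2-en-1-yl)-4-oxo-3,4-dihydro-2H-chromen-6-yl]hexanoic acid (CNP0233409.1)
Conditions: CF3CO2H–CH2Cl2 (1:4), 0 °C
Reagents that add atoms: none
Why: Acid-catalysed tert-butyl ester cleavage through the tert-butyl cation; the arene has no free position, O7 is capped so the prenyl group cannot cyclise to a chroman, and low temperature should hold back alkene protonation and lactonisation onto the 5-OH.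

**Compound list**

1 | ethyl (3S)-3-hydroxybutanoate | C[C@H](O)CC(=O)OCC | starting material
2 | dilithium alkoxide-enolate of 1 (enolate oxygen cis to the carbinol carbon) | [Li+].[Li+].C[C@H]([O-])/C=C(\[O-])OCC | intermediate
3 | ethyl (2S,3S)-3-hydroxy-2-methylbutanoate | O[C@@H](C)[C@H](C)C(=O)OCC | intermediate
4 | ethyl (2S,3S)-2-methyl-3-(triethylsilyloxy)butanoate | CC[Si](CC)(CC)O[C@@H](C)[C@H](C)C(=O)OCC | intermediate
5 | (2S,3S)-N-methoxy-N,2-dimethyl-3-(triethylsilyloxy)butanamide | CC[Si](CC)(CC)O[C@@H](C)[C@H](C)C(=O)N(C)OC | intermediate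
6 | (3S,4S)-3-methyl-4-(triethylsilyloxy)pentan-2-one | CC[Si](CC)(CC)O[C@@H](C)[C@H](C)C(C)=O | intermediate
7 | di-tert-butyl oxalate | CC(C)(C)OC(=O)C(=O)OC(C)(C)C | starting material
8 | lithium enolate of 6 (terminal C=C) | CC[Si](CC)(CC)O[C@@H](C)[C@H](C)C([O-])=C.[Li+] | intermediate
9 | tert-butyl (5S,6S)-5-methyl-2,4-dioxo-6-(triethylsilyloxy)heptanoate | CC[Si](CC)(CC)O[C@@H](C)[C@H](C)C(=O)CC(=O)C(=O)OC(C)(C)C | intermediate
10 | (2S,3S)-2,3-dimethyl-4-oxo-3,4-dihydro-2H-pyran-6-carboxylic acid | O1[C@@H](C)[C@H](C)C(=O)C=C1C(=O)O | intermediate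
11 | 5-bromo-2-methylpent-2-ene | CC(C)=CCCBr | starting material
12 | (2S,3S)-2,3-dimethyl-4-oxo-3,4-dihydro-2H-pyran-6-carbonyl chloride | O1[C@@H](C)[C@H](C)C(=O)C=C1C(=O)Cl | intermediate
13 | (4-methylpent-3-en-1-yl)zinc bromide | CC(C)=CCC[Zn]Br | intermediate
14 | (2S,3S)-2,3-dimethyl-6-(5-methylhex-4-enoyl)-2,3-dihydro-4H-pyran-4-one | O1[C@@H](C)[C@H](C)C(=O)C=C1C(=O)CCC=C(C)C | intermediate
15 | lithium enolate of 14 (side-chain C1=C2) | O1[C@@H](C)[C@H](C)C(=O)C=C1C([O-])=CCC=C(C)C.[Li+] | intermediate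
16 | (2S,3S)-2,3-dimethyl-6-[5-methyl-2-(trifluoroacetyl)hex-4-enoyl]-2,3-dihydro-4H-pyran-4-one | O1[C@@H](C)[C@H](C)C(=O)C=C1C(=O)C(CC=C(C)C)C(=O)C(F)(F)F | intermediate
17 | (2S,3S)-6-(2-diazo-5-methylhex-4-enoyl)-2,3-dimethyl-2,3-dihydro-4H-pyran-4-one | O1[C@@H](C)[C@H](C)C(=O)C=C1C(=O)C(=[N+]=[N-])CC=C(C)C | intermediate
18 | (4S)-4-benzyl-1,3-oxazolidin-2-one | O=C1N[C@@H](Cc2ccccc2)CO1 | starting material
19 | pentanoyl chloride | CCCCC(=O)Cl | starting material
20 | (4S)-4-benzyl-3-pentanoyl-1,3-oxazolidin-2-one | CCCCC(=O)N1[C@@H](Cc2ccccc2)COC1=O | intermediate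
21 | tert-butyl bromoacetate | BrCC(=O)OC(C)(C)C | starting material
22 | sodium (Z)-enolate of 20 | [Na+].CCC/C=C(\[O-])N1[C@@H](Cc2ccccc2)COC1=O | intermediate
23 | tert-butyl (3R)-3-{[(4S)-4-benzyl-2-oxo-1,3-oxazolidin-3-yl]carbonyl}hexanoate | CCC[C@H](CC(=O)OC(C)(C)C)C(=O)N1[C@@H](Cc2ccccc2)COC1=O | intermediate
24 | 4-tert-butyl 1-methyl (2R)-2-propylbutanedioate | CCC[C@H](CC(=O)OC(C)(C)C)C(=O)OC | intermediate
25 | lithium hemiketal alkoxide from 24 and dibromomethyllithium | CCC[C@H](CC(=O)OC(C)(C)C)C([O-])(OC)C(Br)Br.[Li+] | intermediate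
26 | tert-butyl (3R)-3-(dibromoacetyl)hexanoate | CCC[C@H](CC(=O)OC(C)(C)C)C(=O)C(Br)Br | intermediate
27 | dilithium bis-enolate of 26 (dibromo enolate plus ester enolate) | CCC[C@H](C=C([O-])OC(C)(C)C)C([O-])=C(Br)Br.[Li+].[Li+] | intermediate
28 | α-bromo-α-lithio enolate (carbenoid) derived from 27 | CCC[C@H](C=C([O-])OC(C)(C)C)C([O-])=C([Li])Br.[Li+].[Li+] | intermediate
29 | dilithium ynolate / ester enolate | CCC[C@H](C=C([O-])OC(C)(C)C)C#C[O-].[Li+].[Li+] | intermediate
30 | tert-butyl (3R)-3-[(triisopropylsilyloxy)ethynyl]hexanoate | CCC[C@H](CC(=O)OC(C)(C)C)C#CO[Si](C(C)C)(C(C)C)C(C)C | intermediate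
31 | 2-[(2S,3S)-2,3-dimethyl-4-oxo-3,4-dihydro-2H-pyran-6-yl]-5-methylhexa-1,4-dien-1-one (vinylketene) | O1[C@@H](C)[C@H](C)C(=O)C=C1C(CC=C(C)C)=C=O | intermediate
32 | tert-butyl (3R)-3-{3-[(2S,3S)-2,3-dimethyl-4-oxo-3,4-dihydro-2H-pyran-6-yl]-3-(3-methylbut-2-en-1-yl)-4-oxo-2-(triisopropylsilyloxy)cyclobut-1-en-1-yl}hexanoate | O1[C@@H](C)[C@H](C)C(=O)C=C1C2(CC=C(C)C)C(=O)C([C@H](CCC)CC(=O)OC(C)(C)C)=C2O[Si](C(C)C)(C(C)C)C(C)C | intermediate
33 | dienylketene from 4π opening of 32 (pyranonyl group cis to the ketenyl carbon) | O1[C@@H](C)[C@H](C)C(=O)C=C1/C(CC=C(C)C)=C(O[Si](C(C)C)(C(C)C)C(C)C)\C([C@H](CCC)CC(=O)OC(C)(C)C)=C=O | intermediate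
34 | tert-butyl (3R)-3-[(2S,3S)-5-hydroxy-2,3-dimethyl-8-(3-methylbut-2-en-1-yl)-4-oxo-7-(triisopropylsilyloxy)-3,4-dihydro-2H-chromen-6-yl]hexanoate | CCC[C@H](CC(=O)OC(C)(C)C)c1c(O)c2c(c(CC=C(C)C)c1O[Si](C(C)C)(C(C)C)C(C)C)O[C@@H](C)[C@H](C)C2=O | intermediate
35 | tetrabutylammonium 7-phenoxide of desilylated 34 | CCC[C@H](CC(=O)OC(C)(C)C)c1c(O)c2c(c(CC=C(C)C)c1[O-])O[C@@H](C)[C@H](C)C2=O.CCCC[N+](CCCC)(CCCC)CCCC | intermediate
36 | tert-butyl (3R)-3-[(2S,3S)-5-hydroxy-7-methoxy-2,3-dimethyl-8-(3-methylbut-2-en-1-yl)-4-oxo-3,4-dihydro-2H-chromen-6-yl]hexanoate | CCC[C@H](CC(=O)OC(C)(C)C)c1c(O)c2c(c(CC=C(C)C)c1OC)O[C@@H](C)[C@H](C)C2=O | intermediate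
37 | (3R)-3-[(2S,3S)-5-hydroxy-7-methoxy-2,3-dimethyl-8-(3-methylbut-2-en-1-yl)-4-oxo-3,4-dihydro-2H-chromen-6-yl]hexanoic acid | CCC[C@H](CC(=O)O)c1c(O)c2c(c(CC=C(C)C)c1OC)O[C@@H](C)[C@H](C)C2=O | target

**Step count**

Total step count: 15 (fragment A 7, fragment B 5, union and end game 3).
Longest linear sequence: 10 steps (steps 1–7, then 13–15).

**Steps most likely to fail**

1. Step 13. A 1,2-hydride shift from the allylic CH2 may outrun the Wolff shift, and the crowded disubstituted ketene may dimerise faster than it adds the hindered alkyne.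

   The fallback sets out from 10 and returns at 36. It leaves the prenyl group out of the annulation and adds it afterwards.
   - Acid chloride 12, made from 10 as in step 6, is coupled with MeZnCl under Pd(PPh3)4 catalysis to give (2S,3S)-6-acetyl-2,3-dimethyl-2,3-dihydro-4H-pyran-4-one F1.
   - Trifluoroacetylation gives the trifluoromethyl β-diketone F2. Diazo transfer with the reagents of step 7 then gives the terminal diazo ketone (2S,3S)-6-(diazoacetyl)-2,3-dimethyl-2,3-dihydro-4H-pyran-4-one F3. F3 has no hydrogen that can shift and belongs to the classical substrate class of this annulation.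
   - Irradiation with 30 followed by heating should give the 8-unsubstituted 7-silyloxychromanone F4, and Bu4NF/AcOH frees the 5,7-dihydroxychromanone F5.
   - Tsuji–Trost O-allylation of the non-chelated 7-OH with tert-butyl 2-methylbut-3-en-2-yl carbonate and Pd(PPh3)4 gives the 7-(1,1-dimethylallyl) ether F6.
   - An aromatic Claisen rearrangement (toluene, 110 °C), for which C8 is the only open ortho position, delivers the 8-prenyl-5,7-dihydroxychromanone F7.
   - MeI and K2CO3 in acetone then methylate the 7-OH to give 36.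

2. Step 12. Proton transfer between the carbenoid and the ester, attack of t-BuLi on the ester, or silylation of the ester enolate may erode the rearrangement.

   The fallback sets out from 23 and returns at 30. It makes the ynolate by oxidising an acetylide rather than by rearranging a carbenoid.
   - LiBH4 (Et2O, 1 equiv H2O, 0 °C) removes the auxiliary reductively to give tert-butyl (3R)-3-(hydroxymethyl)hexanoate F8.
   - Dess–Martin periodinane gives tert-butyl (3R)-3-formylhexanoate F9.
   - Ohira–Bestmann homologation (dimethyl (1-diazo-2-oxopropyl)phosphonate, K2CO3, MeOH) gives tert-butyl (3R)-3-ethynylhexanoate F10.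
   - One equivalent of n-BuLi at −78 °C gives the lithium acetylide F11.
   - Lithium tert-butyl peroxide (−78 to 0 °C) oxidises it to the lithium ynolate F12, and iPr3SiOTf at −78 °C silylates the oxygen to give 30.

3. Step 15. Protonation of the prenyl double bond or acid-catalysed lactonisation of the freed acid onto the 5-OH may compete with ester cleavage.

   The fallback sets out from 36 and returns at 37. It abandons Brønsted acid for a silyl-transfer cleavage.
   - Me3SiOTf and 2,6-lutidine in CH2Cl2 at 0 °C exchange the tert-butyl group for silicon under buffered aprotic conditions. This gives the trimethylsilyl ester 5-O-trimethylsilyl ether F13.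
   - Its two labile Si–O bonds are hydrolysed by aqueous citric acid in MeOH at 0 °C to give 37.

**Further compounds**

F1 | step 13 | (2S,3S)-6-acetyl-2,3-dimethyl-2,3-dihydro-4H-pyran-4-one | O1[C@@H](C)[C@H](C)C(=O)C=C1C(C)=O
F2 | step 13 | 1-[(2S,3S)-2,3-dimethyl-4-oxo-3,4-dihydro-2H-pyran-6-yl]-4,4,4-trifluorobutane-1,3-dione | O1[C@@H](C)[C@H](C)C(=O)C=C1C(=O)CC(=O)C(F)(F)F
F3 | step 13 | (2S,3S)-6-(diazoacetyl)-2,3-dimethyl-2,3-dihydro-4H-pyran-4-one | O1[C@@H](C)[C@H](C)C(=O)C=C1C(=O)C=[N+]=[N-]
F4 | step 13 | tert-butyl (3R)-3-[(2S,3S)-5-hydroxy-2,3-dimethyl-4-oxo-7-(triisopropylsilyloxy)-3,4-dihydro-2H-chromen-6-yl]hexanoate | CCC[C@H](CC(=O)OC(C)(C)C)c1c(O)c2c(cc1O[Si](C(C)C)(C(C)C)C(C)C)O[C@@H](C)[C@H](C)C2=O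
F5 | step 13 | tert-butyl (3R)-3-[(2S,3S)-5,7-dihydroxy-2,3-dimethyl-4-oxo-3,4-dihydro-2H-chromen-6-yl]hexanoate | CCC[C@H](CC(=O)OC(C)(C)C)c1c(O)c2c(cc1O)O[C@@H](C)[C@H](C)C2=O
F6 | step 13 | tert-butyl (3R)-3-[(2S,3S)-5-hydroxy-2,3-dimethyl-7-(2-methylbut-3-en-2-yloxy)-4-oxo-3,4-dihydro-2H-chromen-6-yl]hexanoate | CCC[C@H](CC(=O)OC(C)(C)C)c1c(O)c2c(cc1OC(C)(C)C=C)O[C@@H](C)[C@H](C)C2=O
F7 | step 13 | tert-butyl (3R)-3-[(2S,3S)-5,7-dihydroxy-2,3-dimethyl-8-(3-methylbut-2-en-1-yl)-4-oxo-3,4-dihydro-2H-chromen-6-yl]hexanoate | CCC[C@H](CC(=O)OC(C)(C)C)c1c(O)c2c(c(CC=C(C)C)c1O)O[C@@H](C)[C@H](C)C2=O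
F8 | step 12 | tert-butyl (3R)-3-(hydroxymethyl)hexanoate | CCC[C@H](CC(=O)OC(C)(C)C)CO
F9 | step 12 | tert-butyl (3R)-3-formylhexanoate | CCC[C@H](CC(=O)OC(C)(C)C)C=O
F10 | step 12 | tert-butyl (3R)-3-ethynylhexanoate | CCC[C@H](CC(=O)OC(C)(C)C)C#C
F11 | step 12 | lithium acetylide of F10 | CCC[C@H](CC(=O)OC(C)(C)C)C#C[Li]
F12 | step 12 | lithium ynolate from F11 | CCC[C@H](CC(=O)OC(C)(C)C)C#C[O-].[Li+]
F13 | step 15 | trimethylsilyl (3R)-3-[(2S,3S)-7-methoxy-2,3-dimethyl-8-(3-methylbut-2-en-1-yl)-4-oxo-5-(trimethylsilyloxy)-3,4-dihydro-2H-chromen-6-yl]hexanoate | CCC[C@H](CC(=O)O[Si](C)(C)C)c1c(O[Si](C)(C)C)c2c(c(CC=C(C)C)c1OC)O[C@@H](C)[C@H](C)C2=O
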